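Ring C is disconnected at both of its bonds to ring A: the aryl ether bond O1–C8a and the aryl ketone bond C4–C4a. One operation makes both by annulating an aryne (triple bond C4a≡C8a), released by fluoride from a geranylated, MOM-protected 2-silylaryl triflate of phloroglucinol type, with an enantiopure β-hydroxy ester that already holds C2, C3, C4 and ring B. The step exploits the C5 oxygen beside C4a, which steers the alkoxide to C8a and the carbanion to C4a for ring closure on the ester, and the symmetry of the ring A oxygenation about the C6–C8a axis, which makes the precursor regiochemically unambiguous. Acidic removal of three MOM groups then gives the target.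

Key step: step 9

Remark: the given stereodescriptor is read as the (2S)-flavanone; flavanone numbering (O1, C2, C3, C4, C4a, C5 to C8, C8a) is used, geranyl = (2E)-3,7-dimethylocta-2,6-dien-1-yl, MOM = methoxymethyl.

Step 1
Reactants: 1 resorcinol
Product: 2 1,3-bis(methoxymethoxy)benzene
Conditions: NaH, MOMCl, DMF, 0 °C to rt
Reagents that add atoms: chloromethyl methyl ether, COCCl
Why: Williamson-type O-alkylation of both phenoxides gives the bis-acetal, which serves later as ortho-directing group and as acid-labile protection.

Step 2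
Reactants: 2 1,3-bis(methoxymethoxy)benzene; 3 geranyl bromide
Product: 5 2-geranyl-1,3-bis(methoxymethoxy)benzene, via aryllithium 4 (not isolated)
Conditions: n-BuLi, THF, 0 °C to rt; then CuI (10 mol %), 3, −78 °C to rt
Reagents that add atoms: none
Why: Directed ortho-metalation, in which the two OMOM groups together direct lithiation to the carbon between them, followed by copper-catalysed SN2 allylation with the primary allylic bromide, should give the linear geranyl arene with the E alkene untouched.

Step 3
Reactants: 5 2-geranyl-1,3-bis(methoxymethoxy)benzene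
Product: 7 4-geranyl-3,5-bis(methoxymethoxy)phenol, via arylboronate 6 (not isolated)
Conditions: [Ir(OMe)(cod)]2 (1.5 mol %), 4,4'-di-tert-butyl-2,2'-bipyridine, B2pin2, THF, 70 °C; then NaOH, H2O2, H2O, 0 °C to rt
Reagents that add atoms: hydrogen peroxide, OO; bis(pinacolato)diboron, CC1(C)OB(OC1(C)C)B1OC(C)(C)C(C)(C)O1 (its boryl group stays only in 6)
Why: Sterically controlled iridium-catalysed C–H borylation should take the only ring C–H without an ortho substituent (para to the geranyl group), and oxidation of the C–B bond with basic peroxide, which does not epoxidise unactivated alkenes, gives the phenol.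

Step 4
Reactants: 7 4-geranyl-3,5-bis(methoxymethoxy)phenol
Product: 8 2-bromo-4-geranyl-3,5-bis(methoxymethoxy)phenol
Conditions: NBS (1.0 equiv), CH2Cl2, −78 °C, dark
Reagents that add atoms: N-bromosuccinimide, O=C1CCC(=O)N1Br
Why: Electrophilic aromatic bromination of a trioxygenated ring should be far faster at −78 °C than attack on the trisubstituted alkenes, and the two open ring positions (both ortho to OH) are equivalent, so one monobromide is expected.

Step 5
Reactants: 8 2-bromo-4-geranyl-3,5-bis(methoxymethoxy)phenol
Product: 11 4-geranyl-3,5-bis(methoxymethoxy)-2-(trimethylsilyl)phenyl trifluoromethanesulfonate, via silyl ether 9 (not isolated), via lithium phenolate 10 (not isolated)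
Conditions: HMDS, THF, 65 °C, then evaporation; n-BuLi, THF, −100 °C; Tf2O, −100 to −78 °C
Reagents that add atoms: hexamethyldisilazane, C[Si](C)(C)N[Si](C)(C)C; trifluoromethanesulfonic anhydride, O=S(=O)(OS(=O)(=O)C(F)(F)F)C(F)(F)F
Why: O-silylation, fast bromine–lithium exchange and 1,3 O-to-C silyl shift (retro-Brook rearrangement) give the ortho-silyl phenolate, which is trapped as the triflate, the standard entry to 2-silylaryl triflate aryne precursors.

Step 6
Reactants: 12 4'-hydroxyacetophenone
Product: 13 1-[4-(methoxymethoxy)phenyl]ethan-1-one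
Conditions: NaH (1.1 equiv), MOMCl, DMF, 0 °C to rt
Reagents that add atoms: chloromethyl methyl ether, COCCl
Why: Williamson-type O-alkylation of the phenoxide, which is far more acidic than the ketone α-position, protects the future 4'-hydroxyl in the same way as the ring A oxygens.

Step 7
Reactants: 13 1-[4-(methoxymethoxy)phenyl]ethan-1-one
Product: 14 methyl 3-[4-(methoxymethoxy)phenyl]-3-oxopropanoate
Conditions: NaH, (MeO)2CO, THF, reflux; then AcOH
Reagents that add atoms: dimethyl carbonate, COC(=O)OC
Why: Crossed Claisen condensation of the ketone enolate with the non-enolisable carbonate is driven to completion by deprotonation of the β-keto ester formed.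

Step 8
Reactants: 14 methyl 3-[4-(methoxymethoxy)phenyl]-3-oxopropanoate
Product: 15 methyl (3S)-3-hydroxy-3-[4-(methoxymethoxy)phenyl]propanoate
Conditions: RuCl(p-cymene)[(S,S)-TsDPEN] (1 mol %), HCO2H/Et3N (5:2), EtOAc, 40 °C
Reagents that add atoms: none
Why: Noyori–Ikariya asymmetric transfer hydrogenation of an aryl ketone, in which the (S,S)-ligand should deliver hydride to the same face as for acetophenone (aryl group over the η6-arene), sets the future C2 stereocenter as S.

Step 9
Reactants: 11 4-geranyl-3,5-bis(methoxymethoxy)-2-(trimethylsilyl)phenyl trifluoromethanesulfonate; 15 methyl (3S)-3-hydroxy-3-[4-(methoxymethoxy)phenyl]propanoate (1.5 equiv)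
Product: 17 (2S)-6-geranyl-5,7-bis(methoxymethoxy)-2-[4-(methoxymethoxy)phenyl]-2,3-dihydro-4H-chromen-4-one, via aryne 16 (not isolated)
Conditions: KF, 18-crown-6, THF, −20 °C to rt; pH 7 buffer quench
Reagents that add atoms: none
Why: Proposed new method: fluoride removes the silyl group of 11 and triflate leaves to give aryne 16 (triple bond C4a≡C8a), the fluoride-activated hydroxyl of 15 adds its oxygen to C8a, and the resulting C4a carbanion attacks the methyl ester and expels methoxide, so that O1–C8a and C4–C4a form in one operation. The closest known reaction types are the aryne annulation of methyl salicylates to xanthones (O-arylation, then acylation of the aryl anion), the O–H addition of aliphatic alcohols to arynes under KF/18-crown-6 and the insertion of arynes into the N–C(O) bond of β-lactams; an open-chain aliphatic β-hydroxy ester has not been shown in this role. Ring C closes by a 6-exo-trig addition–elimination of the aryl anion at the ester carbonyl. No new stereocenter is formed: C2 comes from 15 and keeps its S configuration because the C2–O bond is never broken. The step needs oxygen at C8a and the acyl group at C4a, which the C5 OMOM group secures by polarising the aryne (attack at the distal carbon, carbanion next to oxygen) and by shielding C4a. It also needs acylation of the carbanion to outrun protonation and the product to escape base-induced ring opening, which aprotic THF, low temperature and a neutral quench should secure.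

Step 10
Reactants: 17 (2S)-6-geranyl-5,7-bis(methoxymethoxy)-2-[4-(methoxymethoxy)phenyl]-2,3-dihydro-4H-chromen-4-one
Product: 18 bonannione A
Conditions: HCl (3 M, aq.), MeOH, 50 °C
Reagents that add atoms: none
Why: Acid-catalysed acetal exchange with methanol (conditions of the kind applied to MOM-protected prenylated flavanones) frees the three phenols, while dilute acid at moderate temperature should neither open ring C (C2 is kept) nor cyclise the geranyl chain onto the neighbouring phenols.

Compound list
1 | resorcinol (benzene-1,3-diol) | Oc1cccc(O)c1 | starting material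
2 | 1,3-bis(methoxymethoxy)benzene | COCOc1cccc(OCOC)c1 | intermediate
3 | geranyl bromide, (2E)-1-bromo-3,7-dimethylocta-2,6-diene | CC(C)=CCC/C(C)=C/CBr | starting material
4 | [2,6-bis(methoxymethoxy)phenyl]lithium | [Li]c1c(OCOC)cccc1OCOC | intermediate
5 | 2-geranyl-1,3-bis(methoxymethoxy)benzene | CC(C)=CCC/C(C)=C/Cc1c(OCOC)cccc1OCOC | intermediate
6 | 2-[4-geranyl-3,5-bis(methoxymethoxy)phenyl]-4,4,5,5-tetramethyl-1,3,2-dioxaborolane | CC(C)=CCC/C(C)=C/Cc1c(OCOC)cc(B2OC(C)(C)C(C)(C)O2)cc1OCOC | intermediate
7 | 4-geranyl-3,5-bis(methoxymethoxy)phenol | CC(C)=CCC/C(C)=C/Cc1c(OCOC)cc(O)cc1OCOC | intermediate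
8 | 2-bromo-4-geranyl-3,5-bis(methoxymethoxy)phenol | CC(C)=CCC/C(C)=C/Cc1c(OCOC)cc(O)c(Br)c1OCOC | intermediate
9 | [2-bromo-4-geranyl-3,5-bis(methoxymethoxy)phenoxy]trimethylsilane | CC(C)=CCC/C(C)=C/Cc1c(OCOC)cc(O[Si](C)(C)C)c(Br)c1OCOC | intermediate
10 | lithium 4-geranyl-3,5-bis(methoxymethoxy)-2-(trimethylsilyl)phenolate | CC(C)=CCC/C(C)=C/Cc1c(OCOC)cc([O-])c([Si](C)(C)C)c1OCOC.[Li+] | intermediate
11 | 4-geranyl-3,5-bis(methoxymethoxy)-2-(trimethylsilyl)phenyl trifluoromethanesulfonate | CC(C)=CCC/C(C)=C/Cc1c(OCOC)cc(OS(=O)(=O)C(F)(F)F)c([Si](C)(C)C)c1OCOC | intermediate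
12 | 4'-hydroxyacetophenone | CC(=O)c1ccc(O)cc1 | starting material
13 | 1-[4-(methoxymethoxy)phenyl]ethan-1-one | CC(=O)c1ccc(OCOC)cc1 | intermediate
14 | methyl 3-[4-(methoxymethoxy)phenyl]-3-oxopropanoate | COC(=O)CC(=O)c1ccc(OCOC)cc1 | intermediate
15 | methyl (3S)-3-hydroxy-3-[4-(methoxymethoxy)phenyl]propanoate | COC(=O)C[C@@H](c1ccc(OCOC)cc1)O | intermediate
16 | 4-geranyl-3,5-bis(methoxymethoxy)benzyne (1,2-didehydrobenzene) | CC(C)=CCC/C(C)=C/CC1=C(OCOC)C#CC=C1OCOC | intermediate
17 | (2S)-6-geranyl-5,7-bis(methoxymethoxy)-2-[4-(methoxymethoxy)phenyl]-2,3-dihydro-4H-chromen-4-one | CC(C)=CCC/C(C)=C/Cc1c(OCOC)cc2c(c1OCOC)C(=O)C[C@@H](c1ccc(OCOC)cc1)O2 | intermediate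
18 | bonannione A, (2S)-6-geranyl-5,7-dihydroxy-2-(4-hydroxyphenyl)-2,3-dihydro-4H-chromen-4-one | CC(C)=CCC/C(C)=C/Cc1c(O)cc2c(c1O)C(=O)C[C@@H](c1ccc(O)cc1)O2 | target

Total step count: 10. Longest linear sequence: 7 steps (steps 1, 2, 3, 4, 5, 9, 10, from resorcinol).

Steps most likely to fail

Step 9 (proposed new method). The aryl anion may be protonated before it acylates, which would stop at simple O–H insertion. It may also take a proton from the ester α-position, which would be followed by β-elimination. The C2 configuration may erode through base-induced opening and reclosure of ring C. The fallback sets out from 11 and comes back at 17, using known chemistry only. Commercial 4-(methoxymethoxy)benzaldehyde is condensed with malonic acid (pyridine, piperidine, 90 °C; Doebner condensation) to (2E)-3-[4-(methoxymethoxy)phenyl]prop-2-enoic acid F1. Heating 11 with F1 and CsF in THF at 125 °C in a sealed tube applies the known insertion of arynes into the C–O bond of carboxylic acids (O-arylation by the carboxylate, then 1,3-acyl shift to the carbanion). With the same regiochemistry this should give the 2'-hydroxychalcone (2E)-1-[3-geranyl-6-hydroxy-2,4-bis(methoxymethoxy)phenyl]-3-[4-(methoxymethoxy)phenyl]prop-2-en-1-one F2. NaOAc in ethanol at reflux closes its only free phenol onto the enone (6-endo-trig oxa-Michael addition) to the racemic protected flavanone F3. The enantiomers are separated by preparative chromatography on a cellulose carbamate chiral phase; the 2S enantiomer is 17, and the 2R enantiomer is racemised with base through F2 and recycled.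

Step 4. The electrophilic bromine may attack the two trisubstituted alkenes, and the ring may be brominated twice. The fallback sets out from 7 and comes back at 11, so that steps 4 and 5 are both replaced and no electrophilic halogen meets the geranyl chain. Phenol 7 is acylated with ClCONEt2 (NaH, THF) to 4-geranyl-3,5-bis(methoxymethoxy)phenyl N,N-diethylcarbamate F4. Carbamate-directed ortho-metalation (s-BuLi, TMEDA, THF, −78 °C, then TMSCl; both ortho positions are equivalent) gives 4-geranyl-3,5-bis(methoxymethoxy)-2-(trimethylsilyl)phenyl N,N-diethylcarbamate F5. LiAlH4 in THF cleaves the carbamate to 4-geranyl-3,5-bis(methoxymethoxy)-2-(trimethylsilyl)phenol F6, and Tf2O with pyridine in CH2Cl2 at 0 °C gives 11.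

Step 3. The iridium catalyst may borylate or hydroborate the geranyl alkenes, or be inhibited by the diene. The fallback sets out from 2 and comes back at 7, with the borylation moved ahead of the geranylation. Compound 2 is borylated under the same catalyst to 2-[3,5-bis(methoxymethoxy)phenyl]-4,4,5,5-tetramethyl-1,3,2-dioxaborolane F7, which is oxidised in the same flask (NaOH, H2O2) to 3,5-bis(methoxymethoxy)phenol F8. TIPSCl and imidazole in DMF give [3,5-bis(methoxymethoxy)phenoxy]tri(propan-2-yl)silane F9. Lithiation with n-BuLi in THF at 0 °C should occur between the two OMOM groups, because the bulky silyl ether shields its own ortho positions; CuI-catalysed allylation with 3 then gives [4-geranyl-3,5-bis(methoxymethoxy)phenoxy]tri(propan-2-yl)silane F10. TBAF in THF frees phenol 7.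

Further compounds
F1 | step 9 | (2E)-3-[4-(methoxymethoxy)phenyl]prop-2-enoic acid | COCOc1ccc(/C=C/C(=O)O)cc1
F2 | step 9 | (2E)-1-[3-geranyl-6-hydroxy-2,4-bis(methoxymethoxy)phenyl]-3-[4-(methoxymethoxy)phenyl]prop-2-en-1-one | CC(C)=CCC/C(C)=C/Cc1c(OCOC)cc(O)c(C(=O)/C=C/c2ccc(OCOC)cc2)c1OCOC
F3 | step 9 | racemic 6-geranyl-5,7-bis(methoxymethoxy)-2-[4-(methoxymethoxy)phenyl]-2,3-dihydro-4H-chromen-4-one | CC(C)=CCC/C(C)=C/Cc1c(OCOC)cc2c(c1OCOC)C(=O)CC(c1ccc(OCOC)cc1)O2
F4 | step 4 | 4-geranyl-3,5-bis(methoxymethoxy)phenyl N,N-diethylcarbamate | CC(C)=CCC/C(C)=C/Cc1c(OCOC)cc(OC(=O)N(CC)CC)cc1OCOC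
F5 | step 4 | 4-geranyl-3,5-bis(methoxymethoxy)-2-(trimethylsilyl)phenyl N,N-diethylcarbamate | CC(C)=CCC/C(C)=C/Cc1c(OCOC)cc(OC(=O)N(CC)CC)c([Si](C)(C)C)c1OCOC
F6 | step 4 | 4-geranyl-3,5-bis(methoxymethoxy)-2-(trimethylsilyl)phenol | CC(C)=CCC/C(C)=C/Cc1c(OCOC)cc(O)c([Si](C)(C)C)c1OCOC
F7 | step 3 | 2-[3,5-bis(methoxymethoxy)phenyl]-4,4,5,5-tetramethyl-1,3,2-dioxaborolane | COCOc1cc(OCOC)cc(B2OC(C)(C)C(C)(C)O2)c1
F8 | step 3 | 3,5-bis(methoxymethoxy)phenol | COCOc1cc(O)cc(OCOC)c1
F9 | step 3 | [3,5-bis(methoxymethoxy)phenoxy]tri(propan-2-yl)silane | COCOc1cc(OCOC)cc(O[Si](C(C)C)(C(C)C)C(C)C)c1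
F10 | step 3 | [4-geranyl-3,5-bis(methoxymethoxy)phenoxy]tri(propan-2-yl)silane | CC(C)=CCC/C(C)=C/Cc1c(OCOC)cc(O[Si](C(C)C)(C(C)C)C(C)C)cc1OCOC
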